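**Plan**
- Retrosynthetic cuts, in order: (i) four O–benzyl bonds and the acetyl–O bond (end game); (ii) ring bond C1–C2 of the trihydroxyphenyl ring (retro-Claisen, back to a 2-pyrone); (iii) the ketone C(=O)–ring C1 bond; (iv) the benzylic CH2–aryl bond at C2 of the resorcinol ring.
- Enabling feature: the ketone carbon and ring carbons C2, C4 and C6 of the trihydroxyphenyl ring carry oxygen on every second atom of the run C(=O)–C1–C2–C3–C4–C5–C6, which is a folded tetraketide. The C6O3 ring is an isomer of 4-hydroxy-6-methyl-2-pyrone, whose CH3 is the future ring carbon C1.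
- Forward: 2-iodoresorcinol is desymmetrised (Bn, then MOM) and the C11 chain is attached by a B-alkyl Suzuki coupling. The chain end (Weinreb amide as activating group) then acylates the dianion of triacetic acid lactone, and Mg(OMe)2 exchanges the temporary pyrone ring for the carbocycle.
- End game: benzylation of the three new phenols, MOM removal, acetylation of the only free phenol, then one hydrogenolysis that frees four phenols and leaves the acetate.
- Rings and stereochemistry: the resorcinol ring is bought and the phloroglucinol ring is made last (step 6). There is no stereochemistry to set.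

Key step: step 5

Remark on the chemistry: the target SMILES holds no stereocentre and no stereogenic double bond. The compound is achiral, so the "single enantiomer" is the compound itself.

**Step 1**
Reactants: 1 2-iodoresorcinol (2-iodobenzene-1,3-diol)
Product: 2 3-(benzyloxy)-2-iodophenol
Conditions: BnBr (1.0 equiv, slow addition), K2CO3 (1.0 equiv), acetone, reflux
Reagents that add atoms: benzyl bromide, BrCc1ccccc1
Why: A Williamson etherification with the halide as limiting reagent should stop mainly at the mono-ether, which is separable by chromatography from recovered 1 and from the bis-ether, and this breaks the symmetry of the resorcinol ring.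

**Step 2**
Reactants: 2 3-(benzyloxy)-2-iodophenol
Product: 3 1-(benzyloxy)-2-iodo-3-(methoxymethoxy)benzene
Conditions: NaH, MOMCl, THF–DMF, 0 °C to rt
Reagents that add atoms: chloromethyl methyl ether, COCCl
Why: O-Alkylation of the sodium phenoxide gives the MOM acetal, which withstands Pd, organolithium bases and methoxide, is orthogonal to benzyl, and marks the oxygen that will later carry the acetate.

**Step 3**
Reactants: 4 undec-10-enoyl chloride
Product: 5 N-methoxy-N-methylundec-10-enamide
Conditions: MeNH(OMe)·HCl, K2CO3, CH2Cl2–H2O, 0 °C to rt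
Reagents that add atoms: N,O-dimethylhydroxylamine hydrochloride, CNOC.Cl
Why: A Schotten–Baumann amidation of the acid chloride gives the Weinreb amide, the acyl donor needed for a clean single acylation in step 5.

**Step 4**
Reactants: 5 N-methoxy-N-methylundec-10-enamide; 3 1-(benzyloxy)-2-iodo-3-(methoxymethoxy)benzene
Product: 7 11-[2-(benzyloxy)-6-(methoxymethoxy)phenyl]-N-methoxy-N-methylundecanamide, via B-alkyl-9-BBN borane 6 (not isolated)
Conditions: 9-BBN, THF, 0 °C to rt; then 3, Pd(dppf)Cl2 (cat.), aq. K3PO4, THF–DMF, 60 °C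
Reagents that add atoms: none
Why: 9-BBN adds anti-Markovnikov to the terminal alkene far faster than it touches the amide, and the B-alkyl Suzuki–Miyaura coupling, well known for 2,6-dialkoxyaryl iodides, forms the benzylic C–C bond without a hydrogenation that would endanger the benzyl ether.

**Step 5**
Reactants: 8 4-hydroxy-6-methyl-2H-pyran-2-one (triacetic acid lactone); 7 11-[2-(benzyloxy)-6-(methoxymethoxy)phenyl]-N-methoxy-N-methylundecanamide
Product: 11 6-{12-[2-(benzyloxy)-6-(methoxymethoxy)phenyl]-2-oxododecyl}-4-hydroxy-2H-pyran-2-one, via dilithio triacetic acid lactone 9 (not isolated), via lithium-chelated tetrahedral adduct 10 (not isolated)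
Conditions: 8 (2 equiv), LDA (commercial solution, 4.1 equiv), THF–DMPU, −78 to −20 °C; then 7, −78 to 0 °C; cold 1 M HCl to pH 3
Reagents that add atoms: none
Why: LDA removes first the 4-OH proton and then a proton of the 6-methyl group of 8, and dianion 9 attacks the amide carbonyl of 7 through its last-formed and least stabilised site, the exocyclic CH2, which is the future acyl-bearing ring carbon. Adduct 10 is held as a five-membered lithium chelate until the acid quench, so neither a second addition nor protonation of 9 by the more acidic β-keto product can occur. The closest known reaction type is the terminal (γ) acylation of 1,3-dicarbonyl dianions, known for this pyrone dianion with esters and for related keto-dioxinone dianions with Weinreb amides, and it is the convergent laboratory copy of the union of a fatty acyl starter with a triketide chain on a type III polyketide synthase. No ring closes in this step and the only new stereocentre, the carbinolamine carbon of 10, is lost on collapse to the ketone; the pyrone is a temporary ring that stores the C6O3 triketide until step 6. The step needs site selectivity (CH2 against O-4, C-3 and C-5), secured by the order of basicity within the dianion, and chemoselectivity, secured by the base-stable benzyl and MOM ethers. With this one bond every carbon of the target except the acetyl group is in place.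

**Step 6**
Reactants: 11 6-{12-[2-(benzyloxy)-6-(methoxymethoxy)phenyl]-2-oxododecyl}-4-hydroxy-2H-pyran-2-one
Product: 13 11-[2-(benzyloxy)-6-(methoxymethoxy)phenyl]-1-(2,4,6-trihydroxyphenyl)undecan-1-one, via methyl 3,5,7-trioxo ester 12 (not isolated)
Conditions: Mg(OMe)2 (excess), MeOH, reflux; cold 1 M HCl to pH 3
Reagents that add atoms: none
Why: Methoxide opens the lactone at C-2 to triketo ester 12, whose three ketones are tied up as magnesium enolate chelates so that only the ester carbonyl stays electrophilic, and C-6 closes on it in a 6-exo-trig Claisen (Dieckmann-type) condensation whose product loses methanol and enolises to the aromatic ring (the known biomimetic pyrone-to-acylphloroglucinol conversion).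

**Step 7**
Reactants: 13 11-[2-(benzyloxy)-6-(methoxymethoxy)phenyl]-1-(2,4,6-trihydroxyphenyl)undecan-1-one
Product: 14 11-[2-(benzyloxy)-6-(methoxymethoxy)phenyl]-1-[2,4,6-tris(benzyloxy)phenyl]undecan-1-one
Conditions: BnBr (3.6 equiv), K2CO3, DMF, 60 °C
Reagents that add atoms: benzyl bromide, BrCc1ccccc1
Why: A threefold Williamson etherification in warm DMF, the standard way to 2,4,6-tris(benzyloxy)aryl ketones, should favour oxygen because the acyl group lowers the carbon nucleophilicity of the ring, and the MOM acetal is inert to carbonate.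

**Step 8**
Reactants: 14 11-[2-(benzyloxy)-6-(methoxymethoxy)phenyl]-1-[2,4,6-tris(benzyloxy)phenyl]undecan-1-one
Product: 15 11-[2-(benzyloxy)-6-hydroxyphenyl]-1-[2,4,6-tris(benzyloxy)phenyl]undecan-1-one
Conditions: aq. HCl (cat.), MeOH–THF, 45 °C
Reagents that add atoms: none
Why: Acid-catalysed acetal exchange with methanol removes the only acetal in the molecule, leaves benzyl ethers and ketone untouched, and lays bare the one phenol that is to be acetylated.

**Step 9**
Reactants: 15 11-[2-(benzyloxy)-6-hydroxyphenyl]-1-[2,4,6-tris(benzyloxy)phenyl]undecan-1-one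
Product: 16 3-(benzyloxy)-2-{11-oxo-11-[2,4,6-tris(benzyloxy)phenyl]undecyl}phenyl acetate
Conditions: Ac2O, pyridine, DMAP (cat.), CH2Cl2, 0 °C to rt
Reagents that add atoms: acetic anhydride, CC(=O)OC(C)=O
Why: DMAP-catalysed acetylation meets a single free hydroxyl group, so the position of the acetate is fixed by the protecting-group pattern and not by any selectivity between phenols.

**Step 10**
Reactants: 16 3-(benzyloxy)-2-{11-oxo-11-[2,4,6-tris(benzyloxy)phenyl]undecyl}phenyl acetate
Product: 17 3-hydroxy-2-[11-oxo-11-(2,4,6-trihydroxyphenyl)undecyl]phenyl acetate (target)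
Conditions: H2 (1 atm), 10% Pd/C, EtOAc, rt
Reagents that add atoms: none
Why: Neutral hydrogenolysis in a non-nucleophilic solvent cleaves all four aryl benzyl ethers, the aryl acetate is inert to it, and the electron-rich, chelated aryl ketone resists reduction.

**Compound list**
1 | 2-iodoresorcinol | Oc1cccc(O)c1I | starting material
2 | 3-(benzyloxy)-2-iodophenol | Oc1cccc(OCc2ccccc2)c1I | intermediate
3 | 1-(benzyloxy)-2-iodo-3-(methoxymethoxy)benzene | COCOc1cccc(OCc2ccccc2)c1I | intermediate
4 | undec-10-enoyl chloride | C=CCCCCCCCCC(=O)Cl | starting material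
5 | N-methoxy-N-methylundec-10-enamide | C=CCCCCCCCCC(=O)N(C)OC | intermediate
6 | 11-(9-borabicyclo[3.3.1]nonan-9-yl)-N-methoxy-N-methylundecanamide (not isolated) | CON(C)C(=O)CCCCCCCCCCB1C2CCCC1CCC2 | intermediate
7 | 11-[2-(benzyloxy)-6-(methoxymethoxy)phenyl]-N-methoxy-N-methylundecanamide | CON(C)C(=O)CCCCCCCCCCc1c(OCc2ccccc2)cccc1OCOC | intermediate
8 | 4-hydroxy-6-methyl-2H-pyran-2-one (triacetic acid lactone) | CC1=CC(O)=CC(=O)O1 | starting material
9 | dilithium O-4,6-CH2 dianion of 8 (not isolated) | [Li+].[Li+].[CH2-]C1=CC([O-])=CC(=O)O1 | intermediate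
10 | dilithium tetrahedral adduct of 9 and 7 (racemic, transient, not isolated) | [Li+].[Li+].CON(C)C([O-])(CC1=CC([O-])=CC(=O)O1)CCCCCCCCCCc1c(OCc2ccccc2)cccc1OCOC | intermediate
11 | 6-{12-[2-(benzyloxy)-6-(methoxymethoxy)phenyl]-2-oxododecyl}-4-hydroxy-2H-pyran-2-one | O=C1C=C(O)C=C(CC(=O)CCCCCCCCCCc2c(OCc3ccccc3)cccc2OCOC)O1 | intermediate
12 | methyl 17-[2-(benzyloxy)-6-(methoxymethoxy)phenyl]-3,5,7-trioxoheptadecanoate (present as magnesium chelate, not isolated) | COC(=O)CC(=O)CC(=O)CC(=O)CCCCCCCCCCc1c(OCc2ccccc2)cccc1OCOC | intermediate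
13 | 11-[2-(benzyloxy)-6-(methoxymethoxy)phenyl]-1-(2,4,6-trihydroxyphenyl)undecan-1-one | COCOc1cccc(OCc2ccccc2)c1CCCCCCCCCCC(=O)c1c(O)cc(O)cc1O | intermediate
14 | 11-[2-(benzyloxy)-6-(methoxymethoxy)phenyl]-1-[2,4,6-tris(benzyloxy)phenyl]undecan-1-one | COCOc1cccc(OCc2ccccc2)c1CCCCCCCCCCC(=O)c1c(OCc2ccccc2)cc(OCc2ccccc2)cc1OCc1ccccc1 | intermediate
15 | 11-[2-(benzyloxy)-6-hydroxyphenyl]-1-[2,4,6-tris(benzyloxy)phenyl]undecan-1-one | Oc1cccc(OCc2ccccc2)c1CCCCCCCCCCC(=O)c1c(OCc2ccccc2)cc(OCc2ccccc2)cc1OCc1ccccc1 | intermediate
16 | 3-(benzyloxy)-2-{11-oxo-11-[2,4,6-tris(benzyloxy)phenyl]undecyl}phenyl acetate | CC(=O)Oc1cccc(OCc2ccccc2)c1CCCCCCCCCCC(=O)c1c(OCc2ccccc2)cc(OCc2ccccc2)cc1OCc1ccccc1 | intermediate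
17 | 3-hydroxy-2-[11-oxo-11-(2,4,6-trihydroxyphenyl)undecyl]phenyl acetate | CC(=O)Oc1cccc(O)c1CCCCCCCCCCC(=O)c1c(O)cc(O)cc1O | target

**Step count**
Total step count: 10.
Longest linear sequence: 9 (steps 1, 2, 4, 5, 6, 7, 8, 9, 10).

**Steps most likely to fail**

First, step 6.
- Risk: the opened chain may cyclise in the aldol sense (ester α-carbon onto the C-7 ketone). It may also be cut by retro-Claisen attack of methoxide, or simply close back to the lactone on work-up.
- Fallback: it sets out from 7 and comes back at 14, and it buys the aromatic ring instead of making it.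
  - Commercial 1,3,5-tris(benzyloxy)benzene is brominated (NBS, CH2Cl2, 0 °C) to 1,3,5-tris(benzyloxy)-2-bromobenzene F3.
  - Bromine–lithium exchange (n-BuLi, THF, −78 °C) gives 2,4,6-tris(benzyloxy)phenyllithium F4.
  - Addition of F4 to Weinreb amide 7 gives ketone 14 directly, so that steps 5 to 7 fall away.

Second, step 5.
- Risk: proton transfer from the α-CH2 of the amide to the strongly basic dianion, low solubility of the dianion aggregate, or base-induced loss of formaldehyde from the N–OMe group may outrun the addition.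
- Fallback: it sets out from 7 and comes back at 11, and it replaces acylation by addition and oxidation.
  - DIBAL-H (THF, −78 °C) reduces 7 to 11-[2-(benzyloxy)-6-(methoxymethoxy)phenyl]undecanal F1.
  - Dianion 9 adds to this far more electrophilic carbonyl (a known aldol-type addition of the pyrone dianion) to give racemic 6-{12-[2-(benzyloxy)-6-(methoxymethoxy)phenyl]-2-hydroxydodecyl}-4-hydroxy-2H-pyran-2-one F2.
  - Dess–Martin periodinane (CH2Cl2, rt) oxidises the carbinol, and with it the transient stereocentre, to 11.

Third, step 7.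
- Risk: benzylation at the nucleophilic ring carbons C-3/C-5 may compete, and the two chelated ortho-phenols may react sluggishly.
- Fallback: it sets out from 13 and comes back at 17, and it uses O-acylation in place of O-alkylation.
  - CbzCl and i-Pr2NEt (CH2Cl2, 0 °C) give 2-{11-[2-(benzyloxy)-6-(methoxymethoxy)phenyl]undecanoyl}benzene-1,3,5-triyl tribenzyl tricarbonate F5, since an acyl electrophile reacts at oxygen only.
  - TFA–CH2Cl2 with a little water removes the MOM group to give 2-{11-[2-(benzyloxy)-6-hydroxyphenyl]undecanoyl}benzene-1,3,5-triyl tribenzyl tricarbonate F6.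
  - Ac2O–pyridine gives 3-(benzyloxy)-2-(11-oxo-11-{2,4,6-tris[(benzyloxycarbonyl)oxy]phenyl}undecyl)phenyl acetate F7.
  - Hydrogenolysis (H2, Pd/C, EtOAc) cleaves the benzyl ether and the three benzyl carbonates to give 17.

**Further compounds**
F1 | step 5 | 11-[2-(benzyloxy)-6-(methoxymethoxy)phenyl]undecanal | O=CCCCCCCCCCCc1c(OCc2ccccc2)cccc1OCOC
F2 | step 5 | 6-{12-[2-(benzyloxy)-6-(methoxymethoxy)phenyl]-2-hydroxydodecyl}-4-hydroxy-2H-pyran-2-one (racemic) | O=C1C=C(O)C=C(CC(O)CCCCCCCCCCc2c(OCc3ccccc3)cccc2OCOC)O1
F3 | step 6 | 1,3,5-tris(benzyloxy)-2-bromobenzene | Brc1c(OCc2ccccc2)cc(OCc2ccccc2)cc1OCc1ccccc1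
F4 | step 6 | 2,4,6-tris(benzyloxy)phenyllithium | [Li]c1c(OCc2ccccc2)cc(OCc2ccccc2)cc1OCc1ccccc1
F5 | step 7 | 2-{11-[2-(benzyloxy)-6-(methoxymethoxy)phenyl]undecanoyl}benzene-1,3,5-triyl tribenzyl tricarbonate | COCOc1cccc(OCc2ccccc2)c1CCCCCCCCCCC(=O)c1c(OC(=O)OCc2ccccc2)cc(OC(=O)OCc2ccccc2)cc1OC(=O)OCc1ccccc1
F6 | step 7 | 2-{11-[2-(benzyloxy)-6-hydroxyphenyl]undecanoyl}benzene-1,3,5-triyl tribenzyl tricarbonate | Oc1cccc(OCc2ccccc2)c1CCCCCCCCCCC(=O)c1c(OC(=O)OCc2ccccc2)cc(OC(=O)OCc2ccccc2)cc1OC(=O)OCc1ccccc1
F7 | step 7 | 3-(benzyloxy)-2-(11-oxo-11-{2,4,6-tris[(benzyloxycarbonyl)oxy]phenyl}undecyl)phenyl acetate | CC(=O)Oc1cccc(OCc2ccccc2)c1CCCCCCCCCCC(=O)c1c(OC(=O)OCc2ccccc2)cc(OC(=O)OCc2ccccc2)cc1OC(=O)OCc1ccccc1
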